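Ring B (O, C6, C7, C11, C12) is disconnected at the lactone O–C6 bond. In the target this oxygen is erythro to the C4–C5 epoxide oxygen, whereas a C6 hydroxyl guides a peracid to the threo face of the cis C4=C5 alkene. The C6 carbinol is therefore used as a directing group and then inverted: the C12 carboxylate, held cis to C6 across the C7=C11 alkene, displaces a C6 mesylate, closing the butenolide and correcting C6 in a single operation. The precursor is the (6S)-mesyloxy seco acid: the complete ten-membered ring with both epoxides, the C13 acetate and the C8 senecioate.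

Key step: step 24

Remark: atom labels follow germacrane numbering (ring C1–C10; C11 on C7 carries C12 and C13; C14 on C10, C15 on C4).
Remark: CIP analysis gives the target as (1S,4S,5R,6R,8R,10R) and the seco acid as (1S,4S,5R,6S,8R,10R) with the carboxyl cis to C6; both epoxides are cis with respect to the ring (C2/C9 and C3/C6 cis), so both derive from Z alkenes.
Remark: in dienol 32 the required C6 arrangement is 6R by CIP (C7 outranks the alkene carbon C5); the same arrangement is 6S once C5 is an epoxide carbon.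
Remark: 12 is the commercial acetonide of 1,3-dihydroxyacetone; the C=N geometry drawn for 16 is that expected from the azaenolate and is of no consequence.
Remark: which antipode of the chromium ligand in step 18 directs Re-face addition would be settled by a two-run screen.

Step 1
Reactants: 1 2-(2-bromoethyl)-1,3-dioxane; 2 propyne
Product: 6 2-[(3Z)-4-iodo-3-methylbut-3-en-1-yl]-1,3-dioxane, via Grignard reagent 3 (not isolated), via alkylcopper 4 (not isolated), via alkenylcopper 5 (not isolated)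
Conditions: Mg, Et2O, 25 °C; CuBr·SMe2, Et2O/Me2S, −45 °C; propyne, −25 °C; I2, −50 to 0 °C
Reagents that add atoms: iodine I2 (SMILES: II)
Why: Normant carbocupration: the alkylcopper adds syn across propyne with the alkyl group on the internal carbon, and iodinolysis of the alkenylcopper with retention gives the 1-iodo-2-methylalkene in which iodine (future C5) is cis to the chain (C3).

Step 2
Reactants: 6 2-[(3Z)-4-iodo-3-methylbut-3-en-1-yl]-1,3-dioxane
Product: 7 (4Z)-5-iodo-4-methylpent-4-enal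
Conditions: 2 M HCl, THF, 45 °C
Reagents that add atoms: water (SMILES: O)
Why: Acid-catalysed acetal hydrolysis releases the C1 aldehyde while the vinyl iodide and its geometry are inert to dilute aqueous acid.

Step 3
Reactants: 7 (4Z)-5-iodo-4-methylpent-4-enal; 8 ethyl 2-[bis(2,2,2-trifluoroethoxy)phosphoryl]propanoate
Product: 9 ethyl (2Z,6Z)-7-iodo-2,6-dimethylhepta-2,6-dienoate
Conditions: KN(SiMe3)2, 18-crown-6, THF, −78 °C
Reagents that add atoms: none
Why: Still–Gennari olefination: fast, irreversible elimination from the kinetic adduct of the trifluoroethyl phosphonate gives the Z-trisubstituted enoate, which fixes C9 cis to C2 across C1=C10.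

Step 4
Reactants: 9 ethyl (2Z,6Z)-7-iodo-2,6-dimethylhepta-2,6-dienoate
Product: 10 (2Z,6Z)-7-iodo-2,6-dimethylhepta-2,6-dien-1-ol
Conditions: i-Bu2AlH, CH2Cl2, −78 °C
Reagents that add atoms: none
Why: 1,2-Reduction of the enoate by the aluminium hydride gives the allylic alcohol with both alkene geometries and the carbon–iodine bond intact.

Step 5
Reactants: 10 (2Z,6Z)-7-iodo-2,6-dimethylhepta-2,6-dien-1-ol
Product: 11 (2Z,6Z)-1-bromo-7-iodo-2,6-dimethylhepta-2,6-diene
Conditions: CBr4, PPh3, CH2Cl2, 0 °C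
Reagents that add atoms: carbon tetrabromide (SMILES: BrC(Br)(Br)Br)
Why: Appel bromination proceeds by SN2 attack of bromide on the alkoxyphosphonium ion at the primary allylic carbon, so neither allylic transposition nor Z/E isomerisation is expected at 0 °C.

Step 6
Reactants: 12 2,2-dimethyl-1,3-dioxan-5-one; 13 (R)-1-amino-2-(methoxymethyl)pyrrolidine (RAMP)
Product: 14 (2R)-N-(2,2-dimethyl-1,3-dioxan-5-ylidene)-2-(methoxymethyl)pyrrolidin-1-amine
Conditions: toluene, 4 Å molecular sieves, 60 °C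
Reagents that add atoms: none
Why: Condensation of the ketone with the chiral hydrazine gives the hydrazone that serves as the enolate equivalent for the Enders alkylation.

Step 7
Reactants: 14 (2R)-N-(2,2-dimethyl-1,3-dioxan-5-ylidene)-2-(methoxymethyl)pyrrolidin-1-amine; 11 (2Z,6Z)-1-bromo-7-iodo-2,6-dimethylhepta-2,6-diene
Product: 16 (2R)-N-{(4R)-4-[(2Z,6Z)-7-iodo-2,6-dimethylhepta-2,6-dien-1-yl]-2,2-dimethyl-1,3-dioxan-5-ylidene}-2-(methoxymethyl)pyrrolidin-1-amine, via lithium azaenolate 15 (not isolated)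
Conditions: t-BuLi (1.0 equiv), THF, −78 °C; then 11, −100 to −78 °C
Reagents that add atoms: none
Why: Enders hydrazone alkylation: the chelated lithium azaenolate is alkylated by SN2 at the allylic bromide on the face remote from the methoxymethyl arm, which with the (R)-auxiliary sets C8 as R, and no alkyllithium remains to attack the vinyl iodide.

Step 8
Reactants: 16 (2R)-N-{(4R)-4-[(2Z,6Z)-7-iodo-2,6-dimethylhepta-2,6-dien-1-yl]-2,2-dimethyl-1,3-dioxan-5-ylidene}-2-(methoxymethyl)pyrrolidin-1-amine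
Product: 18 (3R,5Z,9Z)-1,3-dihydroxy-10-iodo-5,9-dimethyldeca-5,9-dien-2-one, via acetonide ketone 17 (not isolated)
Conditions: sat. aq. (CO2H)2, Et2O, 25 °C; then 1 M HCl, THF, 25 °C
Reagents that add atoms: water (SMILES: O)
Why: Two-phase oxalic acid hydrolysis cleaves the hydrazone without epimerising the α-centre, and dilute mineral acid then removes the isopropylidene ketal to give the 1,3-dihydroxy ketone (C6–C7–C8).

Step 9
Reactants: 18 (3R,5Z,9Z)-1,3-dihydroxy-10-iodo-5,9-dimethyldeca-5,9-dien-2-one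
Product: 19 (3R,5Z,9Z)-3-hydroxy-10-iodo-5,9-dimethyl-1-(triethylsilyloxy)deca-5,9-dien-2-one
Conditions: Et3SiCl, imidazole, CH2Cl2, −78 to −40 °C
Reagents that add atoms: chlorotriethylsilane (SMILES: CC[Si](Cl)(CC)CC)
Why: Silylation is selective for the primary C6 hydroxyl over the more hindered secondary C8 hydroxyl, which stays free for esterification.

Step 10
Reactants: 20 ethyl 2-(diethoxyphosphoryl)prop-2-enoate; 21 4-methoxybenzyl alcohol
Product: 22 ethyl 2-(diethoxyphosphoryl)-3-[(4-methoxybenzyl)oxy]propanoate (racemic)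
Conditions: t-BuOK (5 mol%), THF, 0 °C
Reagents that add atoms: none
Why: Oxa-Michael addition of the benzylic alkoxide to the doubly activated acrylate places the protected C12 hydroxymethyl group on the phosphonate carbon, whose racemic centre disappears in step 12.

Step 11
Reactants: 22 ethyl 2-(diethoxyphosphoryl)-3-[(4-methoxybenzyl)oxy]propanoate
Product: 23 2-(diethoxyphosphoryl)-3-[(4-methoxybenzyl)oxy]propanoic acid (racemic)
Conditions: LiOH, THF/H2O, 0 °C; then aq. HCl to pH 3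
Reagents that add atoms: lithium hydroxide (SMILES: [Li+].[OH-])
Why: Saponification gives the acid, and once the carboxylate has formed the α-proton is no longer acidic enough for retro-Michael loss of the ether.

Step 12
Reactants: 19 (3R,5Z,9Z)-3-hydroxy-10-iodo-5,9-dimethyl-1-(triethylsilyloxy)deca-5,9-dien-2-one; 23 2-(diethoxyphosphoryl)-3-[(4-methoxybenzyl)oxy]propanoic acid
Product: 25 (5R)-5-[(2Z,6Z)-7-iodo-2,6-dimethylhepta-2,6-dien-1-yl]-3-{[(4-methoxybenzyl)oxy]methyl}-4-[(triethylsilyloxy)methyl]furan-2(5H)-one, via phosphonate ester 24 (not isolated)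
Conditions: DCC, DMAP (cat.), CH2Cl2, 0 °C; then LiCl, i-Pr2NEt, MeCN, 0 to 25 °C
Reagents that add atoms: none
Why: Steglich esterification of the C8 hydroxyl followed by intramolecular Horner–Wadsworth–Emmons olefination of the C7 ketone under Masamune–Roush conditions closes a butenolide, so the ring itself fixes the geometry of the tetrasubstituted C7=C11 alkene (C13 carbonyl cis to C8, C12 ether cis to C6) while the weak base spares the C8 centre.

Step 13
Reactants: 25 (5R)-5-[(2Z,6Z)-7-iodo-2,6-dimethylhepta-2,6-dien-1-yl]-3-{[(4-methoxybenzyl)oxy]methyl}-4-[(triethylsilyloxy)methyl]furan-2(5H)-one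
Product: 26 (2E,4R,6Z,10Z)-11-iodo-2-{[(4-methoxybenzyl)oxy]methyl}-6,10-dimethyl-3-[(triethylsilyloxy)methyl]undeca-2,6,10-triene-1,4-diol
Conditions: i-Bu2AlH (4 equiv), CH2Cl2, −78 to −20 °C
Reagents that add atoms: none
Why: Exhaustive 1,2-reduction of the butenolide through its lactol gives the ene-1,4-diol, freeing C13–OH and C8–OH while C12 and C6 stay protected and the alkene geometry set by the ring is kept.

Step 14
Reactants: 26 (2E,4R,6Z,10Z)-11-iodo-2-{[(4-methoxybenzyl)oxy]methyl}-6,10-dimethyl-3-[(triethylsilyloxy)methyl]undeca-2,6,10-triene-1,4-diol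
Product: 27 (2Z,4R,6Z,10Z)-4-hydroxy-11-iodo-2-{[(4-methoxybenzyl)oxy]methyl}-6,10-dimethyl-3-[(triethylsilyloxy)methyl]undeca-2,6,10-trien-1-yl acetate
Conditions: AcCl (1.05 equiv), 2,4,6-collidine, CH2Cl2, −78 °C
Reagents that add atoms: acetyl chloride (SMILES: CC(Cl)=O)
Why: Acylation with acetyl chloride and a hindered pyridine base at low temperature is selective for the primary allylic C13 hydroxyl over the secondary C8 hydroxyl.

Step 15
Reactants: 27 (2Z,4R,6Z,10Z)-4-hydroxy-11-iodo-2-{[(4-methoxybenzyl)oxy]methyl}-6,10-dimethyl-3-[(triethylsilyloxy)methyl]undeca-2,6,10-trien-1-yl acetate; 28 3-methylbut-2-enoyl chloride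
Product: 29 (2Z,4R,6Z,10Z)-1-acetoxy-11-iodo-2-{[(4-methoxybenzyl)oxy]methyl}-6,10-dimethyl-3-[(triethylsilyloxy)methyl]undeca-2,6,10-trien-4-yl 3-methylbut-2-enoate
Conditions: pyridine, DMAP (cat.), CH2Cl2, 0 to 25 °C
Reagents that add atoms: none
Why: Nucleophile-catalysed acylation of the secondary allylic alcohol installs the senecioate with retention at C8, pyridine being too weak a base to deconjugate the acyl chloride through its vinylketene.

Step 16
Reactants: 29 (2Z,4R,6Z,10Z)-1-acetoxy-11-iodo-2-{[(4-methoxybenzyl)oxy]methyl}-6,10-dimethyl-3-[(triethylsilyloxy)methyl]undeca-2,6,10-trien-4-yl 3-methylbut-2-enoate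
Product: 30 (2Z,4R)-1-acetoxy-5-{(2R,3S)-3-[(3Z)-4-iodo-3-methylbut-3-en-1-yl]-2-methyloxiran-2-yl}-2-{[(4-methoxybenzyl)oxy]methyl}-3-[(triethylsilyloxy)methyl]pent-2-en-4-yl 3-methylbut-2-enoate
Conditions: L-fructose-derived Shi ketone (30 mol%), KHSO5 (as 2KHSO5·KHSO4·K2SO4), K2CO3, Bu4NHSO4, Na2B4O7 buffer pH 10.5, MeCN/CH2(OMe)2/H2O, 0 °C
Reagents that add atoms: potassium peroxymonosulfate (SMILES: [K+].[O-]S(=O)(=O)OO)
Why: Shi epoxidation: the chiral dioxirane transfers oxygen stereospecifically through a spiro transition state to the electron-rich trisubstituted C1=C10 alkene (the vinyl iodide, the enoate and the hindered, inductively deactivated C7=C11 alkene react far more slowly), and the L-fructose-derived catalyst, by the established enantioface preference for trisubstituted alkenes, gives the cis (1S,10R)-epoxide under reagent control.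

Step 17
Reactants: 30 (2Z,4R)-1-acetoxy-5-{(2R,3S)-3-[(3Z)-4-iodo-3-methylbut-3-en-1-yl]-2-methyloxiran-2-yl}-2-{[(4-methoxybenzyl)oxy]methyl}-3-[(triethylsilyloxy)methyl]pent-2-en-4-yl 3-methylbut-2-enoate
Product: 31 (2E,4R)-1-acetoxy-3-formyl-5-{(2R,3S)-3-[(3Z)-4-iodo-3-methylbut-3-en-1-yl]-2-methyloxiran-2-yl}-2-{[(4-methoxybenzyl)oxy]methyl}pent-2-en-4-yl 3-methylbut-2-enoate
Conditions: (COCl)2, DMSO, CH2Cl2, −78 to −40 °C; then Et3N, −78 to 0 °C
Reagents that add atoms: none
Why: Under Swern conditions a primary triethylsilyl ether is cleaved by the chlorosulfonium reagent and oxidised directly to the aldehyde, which unveils the C6 enal without touching the 4-methoxybenzyl ether, the esters or the epoxide and without isomerising the tetrasubstituted alkene.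

Step 18
Reactants: 31 (2E,4R)-1-acetoxy-3-formyl-5-{(2R,3S)-3-[(3Z)-4-iodo-3-methylbut-3-en-1-yl]-2-methyloxiran-2-yl}-2-{[(4-methoxybenzyl)oxy]methyl}pent-2-en-4-yl 3-methylbut-2-enoate
Product: 32 (1S,4Z,6R,8R,10R)-13-acetoxy-1,10-epoxy-6-hydroxy-12-[(4-methoxybenzyl)oxy]germacra-4,7(11)-dien-8-yl 3-methylbut-2-enoate (C12 cis to C6)
Conditions: CrCl2 (4 equiv), NiCl2 (5 mol%), N-[2-(4-isopropyl-4,5-dihydrooxazol-2-yl)-6-methylphenyl]methanesulfonamide (Re-face-directing antipode), Et3N, THF, 25 °C, 2 mM, slow addition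
Reagents that add atoms: none
Why: Nozaki–Hiyama–Kishi reaction: zerovalent nickel inserts into the C5–I bond, transmetalation gives an alkenyl species of trivalent chromium with retention of the Z geometry, and its 1,2-addition to the C6 aldehyde closes the ten-membered ring at C5–C6 (aided by the cis alkene and cis epoxide as turn elements), the chromium-bound ligand being chosen to direct attack to the Re face so that the carbinol has the arrangement that becomes 6S after epoxidation.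

Step 19
Reactants: 32 (1S,4Z,6R,8R,10R)-13-acetoxy-1,10-epoxy-6-hydroxy-12-[(4-methoxybenzyl)oxy]germacra-4,7(11)-dien-8-yl 3-methylbut-2-enoate
Product: 33 (1S,4S,5R,6S,8R,10R)-13-acetoxy-1,10:4,5-diepoxy-6-hydroxy-12-[(4-methoxybenzyl)oxy]germacr-7(11)-en-8-yl 3-methylbut-2-enoate
Conditions: m-CPBA, NaHCO3, CH2Cl2, 0 °C
Reagents that add atoms: 3-chloroperoxybenzoic acid (SMILES: OOC(=O)c1cccc(Cl)c1)
Why: Hydroxyl-assisted peracid epoxidation: allylic 1,3-strain with the cis C3 substituent holds C6–H in the alkene plane, so the hydrogen-bonded peracid attacks the face bearing the hydroxyl and gives the threo epoxy alcohol (4S,5R), the sense also known for peracid epoxidation of medium-ring cis-cycloalkenols, whereas vanadium/hydroperoxide systems tend to the erythro isomer in such rings and are avoided.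

Step 20
Reactants: 33 (1S,4S,5R,6S,8R,10R)-13-acetoxy-1,10:4,5-diepoxy-6-hydroxy-12-[(4-methoxybenzyl)oxy]germacr-7(11)-en-8-yl 3-methylbut-2-enoate
Product: 34 (1S,4S,5R,6S,8R,10R)-13-acetoxy-1,10:4,5-diepoxy-6-(methanesulfonyloxy)-12-[(4-methoxybenzyl)oxy]germacr-7(11)-en-8-yl 3-methylbut-2-enoate
Conditions: Ms2O, Et3N, DMAP (cat.), CH2Cl2, −20 to 0 °C
Reagents that add atoms: methanesulfonic anhydride (SMILES: CS(=O)(=O)OS(C)(=O)=O)
Why: O-Sulfonylation turns the C6 hydroxyl into a leaving group with retention of configuration, the anhydride avoiding chloride that could substitute the allylic sulfonate, and C12 still being an ether so that no internal nucleophile is present.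

Step 21
Reactants: 34 (1S,4S,5R,6S,8R,10R)-13-acetoxy-1,10:4,5-diepoxy-6-(methanesulfonyloxy)-12-[(4-methoxybenzyl)oxy]germacr-7(11)-en-8-yl 3-methylbut-2-enoate
Product: 35 (1S,4S,5R,6S,8R,10R)-13-acetoxy-1,10:4,5-diepoxy-12-hydroxy-6-(methanesulfonyloxy)germacr-7(11)-en-8-yl 3-methylbut-2-enoate
Conditions: DDQ, CH2Cl2/pH 7 phosphate buffer, 0 °C; used crude at once
Reagents that add atoms: none
Why: Oxidative cleavage of the 4-methoxybenzyl ether by hydride abstraction and hydrolysis frees the C12 hydroxyl under neutral conditions, in which the un-ionised alcohol neither displaces the mesylate nor picks up the C13 acetyl group before it is oxidised.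

Step 22
Reactants: 35 (1S,4S,5R,6S,8R,10R)-13-acetoxy-1,10:4,5-diepoxy-12-hydroxy-6-(methanesulfonyloxy)germacr-7(11)-en-8-yl 3-methylbut-2-enoate
Product: 36 (1S,4S,5R,6S,8R,10R)-13-acetoxy-1,10:4,5-diepoxy-6-(methanesulfonyloxy)-12-oxogermacr-7(11)-en-8-yl 3-methylbut-2-enoate
Conditions: Dess–Martin periodinane, NaHCO3, CH2Cl2, 0 °C
Reagents that add atoms: none
Why: Hypervalent iodine oxidation of the primary allylic alcohol gives the enal under buffered, non-nucleophilic conditions that leave the mesylate, the epoxides and the alkene geometry intact.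

Step 23
Reactants: 36 (1S,4S,5R,6S,8R,10R)-13-acetoxy-1,10:4,5-diepoxy-6-(methanesulfonyloxy)-12-oxogermacr-7(11)-en-8-yl 3-methylbut-2-enoate
Product: 37 (1S,4S,5R,6S,8R,10R)-13-acetoxy-1,10:4,5-diepoxy-6-(methanesulfonyloxy)-8-[(3-methylbut-2-enoyl)oxy]germacr-7(11)-en-12-oic acid (carboxyl cis to C6)
Conditions: NaClO2, NaH2PO4, 2-methylbut-2-ene, t-BuOH/H2O, 0 °C
Reagents that add atoms: sodium chlorite (SMILES: [Na+].[O-]Cl=O)
Why: Pinnick oxidation converts the enal into the carboxylic acid while the alkene scavenger removes hypochlorite, and at about pH 4 the acid stays largely protonated and is isolated cold without premature ring closure.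

Step 24
Reactants: 37 (1S,4S,5R,6S,8R,10R)-13-acetoxy-1,10:4,5-diepoxy-6-(methanesulfonyloxy)-8-[(3-methylbut-2-enoyl)oxy]germacr-7(11)-en-12-oic acid
Product: 38 (1S,4S,5R,6R,8R,10R)-13-acetoxy-1,10:4,5-diepoxy-8-[(3-methylbut-2-enoyl)oxy]germacr-7(11)-en-12,6-olide (CNP0228323.1)
Conditions: Cs2CO3 (0.55 equiv), DMF, 0 to 25 °C
Reagents that add atoms: none
Why: Deprotonation gives the cesium carboxylate, whose oxygen attacks C6 from the side opposite the mesylate in a concerted intramolecular SN2 displacement that forms the O–C6 bond. The closest known reaction type is the invertive lactonisation of γ-sulfonyloxy carboxylates, here a Z-γ-mesyloxy enoate giving a butenolide. Ring B closes in a 5-exo-tet mode, the C7=C11 alkene holding C12 cis to C6 so that the nucleophilic oxygen is already within reach of C6. The new C6 configuration (6R) is fixed by Walden inversion of the (6S)-mesylate, itself derived from the carbinol that directed the C4–C5 epoxidation. The step needs substitution at C6 rather than ionisation, opening of the epoxide at C5 or participation by the C8 ester; the β-oxygen substituents (epoxide, C8 and C13 esters) disfavour the allyl cation, the dipolar aprotic medium and cesium counter-ion raise carboxylate nucleophilicity, and no acyl-transfer path exists because C6 carries no free hydroxyl.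

Compound list
1 | 2-(2-bromoethyl)-1,3-dioxane | BrCCC1OCCCO1 | starting material
2 | propyne | CC#C | starting material
3 | [2-(1,3-dioxan-2-yl)ethyl]magnesium bromide | Br[Mg]CCC1OCCCO1 | intermediate
4 | [2-(1,3-dioxan-2-yl)ethyl]copper (MgBr2·SMe2 complex) | [Cu]CCC1OCCCO1 | intermediate
5 | (Z)-[4-(1,3-dioxan-2-yl)-2-methylbut-1-en-1-yl]copper | [Cu]/C=C(/C)CCC1OCCCO1 | intermediate
6 | 2-[(3Z)-4-iodo-3-methylbut-3-en-1-yl]-1,3-dioxane | I/C=C(/C)CCC1OCCCO1 | intermediate
7 | (4Z)-5-iodo-4-methylpent-4-enal | I/C=C(/C)CCC=O | intermediate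
8 | ethyl 2-[bis(2,2,2-trifluoroethoxy)phosphoryl]propanoate | CCOC(=O)C(C)P(=O)(OCC(F)(F)F)OCC(F)(F)F | starting material
9 | ethyl (2Z,6Z)-7-iodo-2,6-dimethylhepta-2,6-dienoate | CCOC(=O)/C(C)=C\CC/C(C)=C\I | intermediate
10 | (2Z,6Z)-7-iodo-2,6-dimethylhepta-2,6-dien-1-ol | OC/C(C)=C\CC/C(C)=C\I | intermediate
11 | (2Z,6Z)-1-bromo-7-iodo-2,6-dimethylhepta-2,6-diene | BrC/C(C)=C\CC/C(C)=C\I | intermediate
12 | 2,2-dimethyl-1,3-dioxan-5-one | CC1(C)OCC(=O)CO1 | starting material
13 | (R)-1-amino-2-(methoxymethyl)pyrrolidine (RAMP) | COC[C@H]1CCCN1N | starting material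
14 | (2R)-N-(2,2-dimethyl-1,3-dioxan-5-ylidene)-2-(methoxymethyl)pyrrolidin-1-amine | COC[C@H]1CCCN1N=C1COC(C)(C)OC1 | intermediate
15 | lithium azaenolate of hydrazone 14 | COC[C@H]1CCCN1N([Li])C1=COC(C)(C)OC1 | intermediate
16 | (2R)-N-{(4R)-4-[(2Z,6Z)-7-iodo-2,6-dimethylhepta-2,6-dien-1-yl]-2,2-dimethyl-1,3-dioxan-5-ylidene}-2-(methoxymethyl)pyrrolidin-1-amine | COC[C@H]1CCCN1/N=C1/COC(C)(C)O[C@@H]1C/C(C)=C\CC/C(C)=C\I | intermediate
17 | (4R)-4-[(2Z,6Z)-7-iodo-2,6-dimethylhepta-2,6-dien-1-yl]-2,2-dimethyl-1,3-dioxan-5-one | O=C1COC(C)(C)O[C@@H]1C/C(C)=C\CC/C(C)=C\I | intermediate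
18 | (3R,5Z,9Z)-1,3-dihydroxy-10-iodo-5,9-dimethyldeca-5,9-dien-2-one | OCC(=O)[C@H](O)C/C(C)=C\CC/C(C)=C\I | intermediate
19 | (3R,5Z,9Z)-3-hydroxy-10-iodo-5,9-dimethyl-1-(triethylsilyloxy)deca-5,9-dien-2-one | CC[Si](CC)(CC)OCC(=O)[C@H](O)C/C(C)=C\CC/C(C)=C\I | intermediate
20 | ethyl 2-(diethoxyphosphoryl)prop-2-enoate | CCOC(=O)C(=C)P(=O)(OCC)OCC | starting material
21 | 4-methoxybenzyl alcohol | COc1ccc(CO)cc1 | starting material
22 | ethyl 2-(diethoxyphosphoryl)-3-[(4-methoxybenzyl)oxy]propanoate (racemic) | CCOC(=O)C(COCc1ccc(OC)cc1)P(=O)(OCC)OCC | intermediate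
23 | 2-(diethoxyphosphoryl)-3-[(4-methoxybenzyl)oxy]propanoic acid (racemic) | OC(=O)C(COCc1ccc(OC)cc1)P(=O)(OCC)OCC | intermediate
24 | (3R,5Z,9Z)-10-iodo-5,9-dimethyl-2-oxo-1-(triethylsilyloxy)deca-5,9-dien-3-yl 2-(diethoxyphosphoryl)-3-[(4-methoxybenzyl)oxy]propanoate | CC[Si](CC)(CC)OCC(=O)[C@H](OC(=O)C(COCc1ccc(OC)cc1)P(=O)(OCC)OCC)C/C(C)=C\CC/C(C)=C\I | intermediate
25 | (5R)-5-[(2Z,6Z)-7-iodo-2,6-dimethylhepta-2,6-dien-1-yl]-3-{[(4-methoxybenzyl)oxy]methyl}-4-[(triethylsilyloxy)methyl]furan-2(5H)-one | O=C1O[C@H](C/C(C)=C\CC/C(C)=C\I)C(CO[Si](CC)(CC)CC)=C1COCc1ccc(OC)cc1 | intermediate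
26 | (2E,4R,6Z,10Z)-11-iodo-2-{[(4-methoxybenzyl)oxy]methyl}-6,10-dimethyl-3-[(triethylsilyloxy)methyl]undeca-2,6,10-triene-1,4-diol (C13–OH cis to C8) | OC/C(COCc1ccc(OC)cc1)=C(/CO[Si](CC)(CC)CC)[C@H](O)C/C(C)=C\CC/C(C)=C\I | intermediate
27 | (2Z,4R,6Z,10Z)-4-hydroxy-11-iodo-2-{[(4-methoxybenzyl)oxy]methyl}-6,10-dimethyl-3-[(triethylsilyloxy)methyl]undeca-2,6,10-trien-1-yl acetate | CC(=O)OC/C(COCc1ccc(OC)cc1)=C(/CO[Si](CC)(CC)CC)[C@H](O)C/C(C)=C\CC/C(C)=C\I | intermediate
28 | 3-methylbut-2-enoyl chloride | CC(C)=CC(Cl)=O | starting material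
29 | (2Z,4R,6Z,10Z)-1-acetoxy-11-iodo-2-{[(4-methoxybenzyl)oxy]methyl}-6,10-dimethyl-3-[(triethylsilyloxy)methyl]undeca-2,6,10-trien-4-yl 3-methylbut-2-enoate | CC(=O)OC/C(COCc1ccc(OC)cc1)=C(/CO[Si](CC)(CC)CC)[C@H](OC(=O)C=C(C)C)C/C(C)=C\CC/C(C)=C\I | intermediate
30 | (2Z,4R)-1-acetoxy-5-{(2R,3S)-3-[(3Z)-4-iodo-3-methylbut-3-en-1-yl]-2-methyloxiran-2-yl}-2-{[(4-methoxybenzyl)oxy]methyl}-3-[(triethylsilyloxy)methyl]pent-2-en-4-yl 3-methylbut-2-enoate | CC(=O)OC/C(COCc1ccc(OC)cc1)=C(/CO[Si](CC)(CC)CC)[C@H](OC(=O)C=C(C)C)C[C@@]1(C)O[C@H]1CC/C(C)=C\I | intermediate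
31 | (2E,4R)-1-acetoxy-3-formyl-5-{(2R,3S)-3-[(3Z)-4-iodo-3-methylbut-3-en-1-yl]-2-methyloxiran-2-yl}-2-{[(4-methoxybenzyl)oxy]methyl}pent-2-en-4-yl 3-methylbut-2-enoate | CC(=O)OC/C(COCc1ccc(OC)cc1)=C(/C=O)[C@H](OC(=O)C=C(C)C)C[C@@]1(C)O[C@H]1CC/C(C)=C\I | intermediate
32 | (1S,4Z,6R,8R,10R)-13-acetoxy-1,10-epoxy-6-hydroxy-12-[(4-methoxybenzyl)oxy]germacra-4,7(11)-dien-8-yl 3-methylbut-2-enoate (C12 cis to C6) | CC(=O)OC/C(COCc2ccc(OC)cc2)=C1/[C@H](O)/C=C(C)\CC[C@@H]2O[C@]2(C)C[C@H]1OC(=O)C=C(C)C | intermediate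
33 | (1S,4S,5R,6S,8R,10R)-13-acetoxy-1,10:4,5-diepoxy-6-hydroxy-12-[(4-methoxybenzyl)oxy]germacr-7(11)-en-8-yl 3-methylbut-2-enoate | CC(=O)OC/C(COCc2ccc(OC)cc2)=C1/[C@H](O)[C@H]2O[C@@]2(C)CC[C@@H]2O[C@]2(C)C[C@H]1OC(=O)C=C(C)C | intermediate
34 | (1S,4S,5R,6S,8R,10R)-13-acetoxy-1,10:4,5-diepoxy-6-(methanesulfonyloxy)-12-[(4-methoxybenzyl)oxy]germacr-7(11)-en-8-yl 3-methylbut-2-enoate | CC(=O)OC/C(COCc2ccc(OC)cc2)=C1/[C@H](OS(C)(=O)=O)[C@H]2O[C@@]2(C)CC[C@@H]2O[C@]2(C)C[C@H]1OC(=O)C=C(C)C | intermediate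
35 | (1S,4S,5R,6S,8R,10R)-13-acetoxy-1,10:4,5-diepoxy-12-hydroxy-6-(methanesulfonyloxy)germacr-7(11)-en-8-yl 3-methylbut-2-enoate | CC(=O)OC/C(CO)=C1/[C@H](OS(C)(=O)=O)[C@H]2O[C@@]2(C)CC[C@@H]2O[C@]2(C)C[C@H]1OC(=O)C=C(C)C | intermediate
36 | (1S,4S,5R,6S,8R,10R)-13-acetoxy-1,10:4,5-diepoxy-6-(methanesulfonyloxy)-12-oxogermacr-7(11)-en-8-yl 3-methylbut-2-enoate | CC(=O)OC/C(C=O)=C1/[C@H](OS(C)(=O)=O)[C@H]2O[C@@]2(C)CC[C@@H]2O[C@]2(C)C[C@H]1OC(=O)C=C(C)C | intermediate
37 | (1S,4S,5R,6S,8R,10R)-13-acetoxy-1,10:4,5-diepoxy-6-(methanesulfonyloxy)-8-[(3-methylbut-2-enoyl)oxy]germacr-7(11)-en-12-oic acid (carboxyl cis to C6) | CC(=O)OC/C(C(O)=O)=C1/[C@H](OS(C)(=O)=O)[C@H]2O[C@@]2(C)CC[C@@H]2O[C@]2(C)C[C@H]1OC(=O)C=C(C)C | intermediate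
38 | (1S,4S,5R,6R,8R,10R)-13-acetoxy-1,10:4,5-diepoxy-8-[(3-methylbut-2-enoyl)oxy]germacr-7(11)-en-12,6-olide (CNP0228323.1) | CC(=O)OCC1=C2[C@@H](OC1=O)[C@H]1O[C@@]1(C)CC[C@@H]1O[C@]1(C)C[C@H]2OC(=O)C=C(C)C | target

Total step count: 24. Longest linear sequence: 21 steps (steps 1–5, 7–9, 12–24).

Steps most likely to fail

Step 18. The ring closure may be outrun by intermolecular coupling, and the conformation of the forming ring may override the ligand and deliver the alkenyl group to the other aldehyde face. The fallback moves control of C6 from the carbon–carbon bond formation to a ketone reduction. Aldehyde 31 is cyclised without ligand (CrCl2, NiCl2 cat., DMSO/THF, high dilution), giving the C6-epimeric dienol F1 alone or mixed with 32. The carbinol is oxidised with Dess–Martin periodinane to the cross-conjugated dienone F2. Reduction with (S)-2-methyl-CBS-oxazaborolidine and catecholborane (toluene, −78 °C), treating the fully substituted C7 alkenyl group as the large substituent, returns the route to 32.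

Step 19. The ring conformation may expose the wrong alkene face to the peracid, or hydrogen-bond delivery may be weak, so that facial selectivity is poor or reversed. The fallback replaces hydroxyl direction by reagent control. Dienol 32 is silylated (Et3SiOSO2CF3, 2,6-lutidine) to the silyl ether F3. Epoxidation with the D-fructose-derived Shi ketone and KHSO5, the antipode predicted to give the (4S,5R)-epoxide, gives the epoxy silyl ether F4. HF·pyridine then frees the carbinol and the route is rejoined at 33.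

Step 24. Ionisation of the allylic mesylate, participation by the C8 ester or attack of the carboxylate at the C5 epoxide carbon may compete with direct displacement, and the free C12 hydroxyl of step 21 may close an ether ring before it is oxidised. The fallback separates inversion from ring closure. Mesylate 34, with C12 still protected, is displaced with ClCH2CO2Cs and 18-crown-6 in toluene to give the inverted (6R)-chloroacetate F5. Thiourea/NaHCO3 removes the chloroacetyl group selectively to give the (6R)-alcohol F6. DDQ frees C12 to give the diol F7. TEMPO/PhI(OAc)2 oxidises the primary allylic alcohol through the lactol to the lactone with retention at C6, arriving at 38.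

Further compounds
F1 | step 18 | (1S,4Z,6S,8R,10R)-13-acetoxy-1,10-epoxy-6-hydroxy-12-[(4-methoxybenzyl)oxy]germacra-4,7(11)-dien-8-yl 3-methylbut-2-enoate (C6 epimer of 32) | CC(=O)OC/C(COCc2ccc(OC)cc2)=C1/[C@@H](O)/C=C(C)\CC[C@@H]2O[C@]2(C)C[C@H]1OC(=O)C=C(C)C
F2 | step 18 | (1S,4Z,8R,10R)-13-acetoxy-1,10-epoxy-12-[(4-methoxybenzyl)oxy]-6-oxogermacra-4,7(11)-dien-8-yl 3-methylbut-2-enoate | CC(=O)OC/C(COCc2ccc(OC)cc2)=C1/C(=O)/C=C(C)\CC[C@@H]2O[C@]2(C)C[C@H]1OC(=O)C=C(C)C
F3 | step 19 | (1S,4Z,6R,8R,10R)-13-acetoxy-1,10-epoxy-12-[(4-methoxybenzyl)oxy]-6-(triethylsilyloxy)germacra-4,7(11)-dien-8-yl 3-methylbut-2-enoate | CC(=O)OC/C(COCc2ccc(OC)cc2)=C1/[C@H](O[Si](CC)(CC)CC)/C=C(C)\CC[C@@H]2O[C@]2(C)C[C@H]1OC(=O)C=C(C)C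
F4 | step 19 | (1S,4S,5R,6S,8R,10R)-13-acetoxy-1,10:4,5-diepoxy-12-[(4-methoxybenzyl)oxy]-6-(triethylsilyloxy)germacr-7(11)-en-8-yl 3-methylbut-2-enoate | CC(=O)OC/C(COCc2ccc(OC)cc2)=C1/[C@H](O[Si](CC)(CC)CC)[C@H]2O[C@@]2(C)CC[C@@H]2O[C@]2(C)C[C@H]1OC(=O)C=C(C)C
F5 | step 24 | (1S,4S,5R,6R,8R,10R)-13-acetoxy-6-(chloroacetoxy)-1,10:4,5-diepoxy-12-[(4-methoxybenzyl)oxy]germacr-7(11)-en-8-yl 3-methylbut-2-enoate | CC(=O)OC/C(COCc2ccc(OC)cc2)=C1/[C@@H](OC(=O)CCl)[C@H]2O[C@@]2(C)CC[C@@H]2O[C@]2(C)C[C@H]1OC(=O)C=C(C)C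
F6 | step 24 | (1S,4S,5R,6R,8R,10R)-13-acetoxy-1,10:4,5-diepoxy-6-hydroxy-12-[(4-methoxybenzyl)oxy]germacr-7(11)-en-8-yl 3-methylbut-2-enoate | CC(=O)OC/C(COCc2ccc(OC)cc2)=C1/[C@@H](O)[C@H]2O[C@@]2(C)CC[C@@H]2O[C@]2(C)C[C@H]1OC(=O)C=C(C)C
F7 | step 24 | (1S,4S,5R,6R,8R,10R)-13-acetoxy-1,10:4,5-diepoxy-6,12-dihydroxygermacr-7(11)-en-8-yl 3-methylbut-2-enoate | CC(=O)OC/C(CO)=C1/[C@@H](O)[C@H]2O[C@@]2(C)CC[C@@H]2O[C@]2(C)C[C@H]1OC(=O)C=C(C)C
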